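Temperature is what separates blue, grey and green, and red changes it after 15 min, so begin with what heat does to target.

all flasks: starting material 20 mM

| charge | protic impurity | temperature | remark | time |
|---|---|---|---|---|
| birch | 2.8 mM | 50 °C | run made earlier |  |
| oak | 4.4 mM | 72 °C | run made earlier |  |
| red | 2.00 mM |  | at 40 °C until 15 min, from then on at 80 °C | 30 min |
| blue | 2.00 mM | 60 °C |  | 30 min |
| grey | 2.00 mM | 40 °C |  | 30 min |
| green | 2.00 mM | 80 °C |  | 30 min |

Red, blue, grey and green hold 2.00 mM of protic impurity against 20 mM of starting material. If the quench takes one for one, and as long as no isomer of the product forms, a pool of 90.0% stays for starting material and target together.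

- birch (time / min: target / %, starting material / %): 2.50: 4.5, 93.8; 8.00: 12.4, 83.2; 12.0: 16.2, 77.4; 20.0: 21.9, 69.1; 30.0: 26.0, 63.2; 40.0: 28.5, 59.8
- oak (time / min: target / %, starting material / %): 2.00: 17.8, 75.0; 4.00: 19.5, 68.9; 6.00: 19.0, 66.3; 8.00: 18.0, 64.6; 12.0: 17.8, 61.5; 15.0: 17.1, 61.4

(each reading ± 0.3 percentage points)

- amounts and yields of target count crystals too
- given per volume of solution although it is solid: crystals
- steps that have been proposed: starting material + protic impurity -> quenched substrate; target <-> isomer of the product; crystals <-> target; starting material <-> target

Oak tests that pool: its impurity leaves 78.0%, and target plus starting material read 78.5% at 15.0 min. But target does not take the whole pool in oak, so call the rest ratio the value of [target]/[starting material], dissolved target counted, at which the step starting material <-> target stands still; it is that step's equilibrium constant. Oak's ratio goes from 0.287 at 6.00 min to 0.279 at 15.0 min, so that is its reading at 72 °C.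

Birch is still moving, so replace its curve by mean rates over two stretches. From 2.50 min to 8.00 min, target grows by 0.0162 /min of the mean starting material at a mean ratio of 0.0955. From 30.0 min to 40.0 min, it grows by 0.00407 /min at 0.443. If making goes with [starting material] and undoing with [target], that rate is a straight line in the ratio, and it reaches zero at 0.559 for 50 °C.

Heat lowers the ratio. Taking its logarithm as straight in temperature, I get 0.407 at 60 °C and 0.216 as the rest ratio at 80 °C. If both flasks reach their rest ratio by the end, the pool gives target 26.1% in blue and 16.0% in green. Red's hot stage should land beside green. Grey, colder than birch, should stay under birch's 26.0% at 30.0 min.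

* the flask that comes out highest in amount of target, in percent of the starting material charged, or "all alike" when all lie within 1.5 percentage points (red / blue / grey / green / all alike)
* target at the end, in percent of the starting material charged, red
* target at the end, in percent of the starting material charged, blue
* target at the end, in percent of the starting material charged, grey
* target at the end, in percent of the starting material charged, green

The forecast names blue, with 16.9% for red, 25.9% for blue, 14.3% for grey and 16.9% for green, above my green, saying that red's hot stage “relaxes fully, erasing its history”.

The flasks give 15.7% for red, 26.1% for blue, 13.8% for grey and 15.1% for green, so blue is highest.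

    starting material + protic impurity → quenched substrate (k = 0.0935 /M/s, Ea = 59.0 kJ/mol)
    target ⇌ isomer of the product (K = 1.24, k = 2.50 × 10⁻⁵ /s, Ea = 112 kJ/mol, ΔH = 60.0 kJ/mol)
    crystals ⇌ target, rate k3*(cs3 - [target]) while solid is left; crystals form when [target] > cs3 (solubility = 8.00 mM, k = 0.0703 /s)
    starting material ⇌ target (K = 0.410, k = 9.77 × 10⁻⁴ /s, Ea = 101 kJ/mol, ΔH = −30.0 kJ/mol)
    (constants at 60 °C)

The undoing of target into starting material is the main reason that green stands at 15.1%; with it taken away, green reaches 77.9%. Green's [target]/[starting material] is 0.221 against the rest ratio 0.216, although 6.60% of the charge has gone to the isomer of the product. The neighbour like red but with 80 mM of starting material holds 39.8% as crystals, and its dissolved target over starting material is 0.221.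

All runs were generated by integration for an exercise, and the scatter is random.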